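**Retrosynthetic overview**
- The target is the 3,5-di-C-prenyl derivative of isocotoin (2,4-dihydroxy-6-methoxybenzophenone); it is achiral.
- Disconnect both aryl–CH2 (prenyl) bonds: isocotoin dianion plus two prenyl bromide (phenoxide C-alkylation).
- Disconnect the aryl–C(=O) bond: 5-methoxyresorcinol plus benzonitrile (Houben–Hoesch).
- No ring is formed; both benzene rings are bought.

Assumption: the target has no stereocentre, so the "single enantiomer" requirement is moot; 5-methoxyresorcinol, benzonitrile and prenyl bromide are taken as commercial.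

**Step 1**
Reactants: 1 5-methoxyresorcinol (5-methoxybenzene-1,3-diol); 2 benzonitrile
Product: 4 (2,4-dihydroxy-6-methoxyphenyl)(phenyl)methanone (isocotoin), via ketiminium chloride 3 (not isolated)
Conditions: ZnCl2, HCl (g), Et2O, 0 °C → rt; then H2O, reflux; chromatography to remove the minor 2,6-dihydroxy-4-methoxy isomer
Reagents that add atoms: water (O)
Why: Houben–Hoesch acylation, in which the HCl/ZnCl2-activated nitrile attacks the electron-rich ring at C4/C6 (two equivalent sites, para to one OH and ortho to OMe), the ketiminium salt 3 is hydrolysed to the ketone, and the mild Lewis acid leaves the methyl ether intact; no stereocentre is formed.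

**Step 2**
Reactants: 4 isocotoin; 5 prenyl bromide (1-bromo-3-methylbut-2-ene, 2.3 equiv, added in portions)
Product: 7 [2,4-dihydroxy-6-methoxy-3,5-bis(3-methylbut-2-en-1-yl)phenyl](phenyl)methanone (target; achiral), via 3-prenylisocotoin 6 (not isolated)
Conditions: 10% aq KOH, 0 °C → rt, N2; then cold 1 M HCl to pH 4; chromatography
Reagents that add atoms: none
Why: Phenoxide C-alkylation (C-prenylation of an acylphloroglucinol-type dianion), in which water solvates the phenoxide oxygens and so favours C- over O-alkylation, C3 between the two O⁻ reacting first and C5 (ortho to 4-O⁻, para to 2-O⁻) second; no stereocentre is formed.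

**Compound list**
1 | 5-methoxyresorcinol (5-methoxybenzene-1,3-diol) | COc1cc(O)cc(O)c1 | starting material
2 | benzonitrile | N#Cc1ccccc1 | starting material
3 | (2,4-dihydroxy-6-methoxyphenyl)(phenyl)methaniminium chloride | COc1cc(O)cc(O)c1C(=[NH2+])c1ccccc1.[Cl-] | intermediate
4 | (2,4-dihydroxy-6-methoxyphenyl)(phenyl)methanone (isocotoin) | COc1cc(O)cc(O)c1C(=O)c1ccccc1 | intermediate
5 | prenyl bromide (1-bromo-3-methylbut-2-ene) | CC(C)=CCBr | starting material
6 | [2,4-dihydroxy-6-methoxy-3-(3-methylbut-2-en-1-yl)phenyl](phenyl)methanone (3-prenylisocotoin) | COc1cc(O)c(CC=C(C)C)c(O)c1C(=O)c1ccccc1 | intermediate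
7 | [2,4-dihydroxy-6-methoxy-3,5-bis(3-methylbut-2-en-1-yl)phenyl](phenyl)methanone | COc1c(CC=C(C)C)c(O)c(CC=C(C)C)c(O)c1C(=O)c1ccccc1 | target

**Total step count:** 2
**Longest linear sequence:** 2 steps

**Steps most likely to fail**
The route has only two steps, so both are ranked and there is no third.

1. Step 2 (most risky). The double C-prenylation can give O-prenyl ethers, the dearomatised 3,3-diprenyl dienone, or stop at 6; a modest yield is expected. The fallback abandons phenoxide alkylation and installs all three ring substituents by directed ortho-metalation; it sets out from 1 and comes back to the route at 7. Compound 1 is treated with NaH and MOMCl (DMF, 0 °C) to give 1-methoxy-3,5-bis(methoxymethoxy)benzene F1. n-BuLi (THF, 0 °C) lithiates between the two OMOM groups, and CuI followed by 5 gives 5-methoxy-1,3-bis(methoxymethoxy)-2-(3-methylbut-2-en-1-yl)benzene F2. A second n-BuLi/TMEDA lithiation between OMOM and OMe, then CuI and 5, gives 1-methoxy-3,5-bis(methoxymethoxy)-2,4-bis(3-methylbut-2-en-1-yl)benzene F3. Lithiation of the last ring CH and quench with N-methoxy-N-methylbenzamide (CON(C)C(=O)c1ccccc1) gives the bis-MOM ketone [2-methoxy-4,6-bis(methoxymethoxy)-3,5-bis(3-methylbut-2-en-1-yl)phenyl](phenyl)methanone F4. HCl in MeOH at rt removes both MOM groups to give 7.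

2. Step 1. The Hoesch reaction may favour the 2,6-dihydroxy-4-methoxy isomer (cotoin) or give a mixture that is hard to separate. The fallback puts the methyl group on after the acylation; it sets out from 2 and comes back to the route at 4. Compound 2 and commercial phloroglucinol (Oc1cc(O)cc(O)c1) under the same Hoesch conditions give the symmetric (2,4,6-trihydroxyphenyl)(phenyl)methanone F5, where no regiochemical question arises. MOMCl (2.2 equiv) and K2CO3 in acetone protect the 4-OH and one ortho OH, leaving the carbonyl-chelated OH free, to give [2-hydroxy-4,6-bis(methoxymethoxy)phenyl](phenyl)methanone F6. MeI and K2CO3 in DMF methylate the remaining OH to give [2-methoxy-4,6-bis(methoxymethoxy)phenyl](phenyl)methanone F7. HCl in MeOH at rt removes the MOM groups to give 4.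

**Further compounds**
F1 | step 2 | 1-methoxy-3,5-bis(methoxymethoxy)benzene | COCOc1cc(OC)cc(OCOC)c1
F2 | step 2 | 5-methoxy-1,3-bis(methoxymethoxy)-2-(3-methylbut-2-en-1-yl)benzene | COCOc1cc(OC)cc(OCOC)c1CC=C(C)C
F3 | step 2 | 1-methoxy-3,5-bis(methoxymethoxy)-2,4-bis(3-methylbut-2-en-1-yl)benzene | COCOc1cc(OC)c(CC=C(C)C)c(OCOC)c1CC=C(C)C
F4 | step 2 | [2-methoxy-4,6-bis(methoxymethoxy)-3,5-bis(3-methylbut-2-en-1-yl)phenyl](phenyl)methanone | COCOc1c(C(=O)c2ccccc2)c(OC)c(CC=C(C)C)c(OCOC)c1CC=C(C)C
F5 | step 1 | (2,4,6-trihydroxyphenyl)(phenyl)methanone | O=C(c1ccccc1)c1c(O)cc(O)cc1O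
F6 | step 1 | [2-hydroxy-4,6-bis(methoxymethoxy)phenyl](phenyl)methanone | COCOc1cc(O)c(C(=O)c2ccccc2)c(OCOC)c1
F7 | step 1 | [2-methoxy-4,6-bis(methoxymethoxy)phenyl](phenyl)methanone | COCOc1cc(OC)c(C(=O)c2ccccc2)c(OCOC)c1
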